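**Plan**

- Cuts: the pyranone ring is cut first, back to an arylacetaldehyde arm plus a dioxinone four-carbon unit. Then the C1–C8a bond of the tetralone is cut, then C2–C3 (Reformatsky) and C4–C(aroyl) (aldol). This leaves a ring A acetic acid and the aroyl-ring aldehyde, both made from methyl 3,5-dihydroxyphenylacetate.
- Enabling feature: C1 (ring ketone) is bonded to C8a of ring A, ortho to the C8 phenol oxygen. C1–C2–C3–C4 plus the aroyl carbon map onto a 4-hydroxy-4-methyl δ-lactone (C1 = lactone carbonyl, aroyl carbon = carbinol carbon carrying the ring oxygen) whose C5 bears ring A with bromine at the future C8a.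
- Forward order: the aldol joins the two arenes; methyl ketone, then bromoacetate; SmI2 closes the δ-lactone; aryllithium attack exchanges the lactone for ring B; oxidation gives the aroyl ketone; the side arm is grown into the pyranone (last ring); desilylation and hydrogenolysis finish.
- Stereochemistry: C4 comes from the boron aldol of the (R)-4-benzyl-oxazolidinone imide. C3 comes from the samarium-bridged Reformatsky transition state, relayed by the aldol carbinol centre, which is oxidised afterwards. The ring switch touches neither centre.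

Key step: step 14

Remark: positions are numbered as in 3,4-dihydronaphthalen-1(2H)-one (C1 ring ketone, C3 tertiary carbinol, C4 aroyl-bearing carbon; target 3R,4S); the silyl dienol ether 27 is made rather than bought, and the two carbinol epimers of 28 are carried on together because that centre is oxidised in step 20.

**Route**

Step 1
Reactants: 1 methyl 2-(3,5-dihydroxyphenyl)acetate
Product: 2 methyl 2-[3,5-bis(benzyloxy)phenyl]acetate
Conditions: BnBr, K2CO3, DMF, rt
Reagents that add atoms: benzyl bromide, BrCc1ccccc1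
Why: Williamson etherification of the two phenols with K2CO3, a base too weak to deprotonate the arylacetate α-position, so only O-benzylation is expected.

Step 2
Reactants: 2 methyl 2-[3,5-bis(benzyloxy)phenyl]acetate
Product: 3 methyl 2-[3,5-bis(benzyloxy)-2-bromophenyl]acetate
Conditions: NBS, MeCN, 0 °C
Reagents that add atoms: N-bromosuccinimide, O=C1CCC(=O)N1Br
Why: Electrophilic aromatic bromination of the electron-rich ring is expected at C2, which is para to one benzyloxy group, ortho to the other and less shielded than the position between the two ethers, the regiochemistry known for 3,5-dialkoxyphenylacetates.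

Step 3
Reactants: 3 methyl 2-[3,5-bis(benzyloxy)-2-bromophenyl]acetate
Product: 4 2-[3,5-bis(benzyloxy)-2-bromophenyl]acetic acid
Conditions: LiOH, THF/H2O, rt; then 1 M HCl
Reagents that add atoms: lithium hydroxide, [Li+].[OH-]
Why: Saponification of the methyl ester, to which the aryl bromide and the benzyl ethers are inert.

Step 4
Reactants: 4 2-[3,5-bis(benzyloxy)-2-bromophenyl]acetic acid; 5 (R)-4-benzyl-1,3-oxazolidin-2-one
Product: 7 (R)-4-benzyl-3-{2-[3,5-bis(benzyloxy)-2-bromophenyl]acetyl}-1,3-oxazolidin-2-one, via mixed pivalic anhydride 6 (not isolated)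
Conditions: PivCl, Et3N, THF, −20 °C; then 5, LiCl, −20 °C → rt
Reagents that add atoms: none
Why: Mixed-anhydride N-acylation of the oxazolidinone under LiCl/Et3N activation, a standard way to load the auxiliary without pre-forming its lithium salt.

Step 5
Reactants: 3 methyl 2-[3,5-bis(benzyloxy)-2-bromophenyl]acetate
Product: 8 2-[3,5-bis(benzyloxy)-2-bromophenyl]ethan-1-ol
Conditions: LiBH4, THF, 0 °C → rt
Reagents that add atoms: none
Why: Hydride reduction of the ester with LiBH4 gives the primary alcohol and leaves the aryl bromide and benzyl ethers untouched.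

Step 6
Reactants: 8 2-[3,5-bis(benzyloxy)-2-bromophenyl]ethan-1-ol
Product: 9 {2-[3,5-bis(benzyloxy)-2-bromophenyl]ethoxy}triethylsilane
Conditions: TESCl, imidazole, CH2Cl2, 0 °C
Reagents that add atoms: chlorotriethylsilane, CC[Si](Cl)(CC)CC
Why: Silylation of the primary alcohol; the triethylsilyl ether is chosen because a primary one can later be removed with mild acid next to a hindered tertiary one.

Step 7
Reactants: 9 {2-[3,5-bis(benzyloxy)-2-bromophenyl]ethoxy}triethylsilane
Product: 11 2,4-bis(benzyloxy)-6-[2-(triethylsilyloxy)ethyl]benzaldehyde, via aryllithium 10 (not isolated)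
Conditions: n-BuLi, THF, −78 °C; DMF, −78 → 0 °C; then H2O
Reagents that add atoms: N,N-dimethylformamide, CN(C)C=O
Why: Bromine–lithium exchange in the cold followed by formylation of the aryllithium with DMF (Bouveault aldehyde synthesis), which the silyl and benzyl ethers tolerate.

Step 8
Reactants: 7 ring A acetyl imide; 11 aroyl-ring aldehyde
Product: 13 (R)-4-benzyl-3-[(2R,3R)-3-{2,4-bis(benzyloxy)-6-[2-(triethylsilyloxy)ethyl]phenyl}-2-[3,5-bis(benzyloxy)-2-bromophenyl]-3-hydroxypropanoyl]-1,3-oxazolidin-2-one, via Z-dibutylboron enolate 12 (not isolated)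
Conditions: Bu2BOTf, iPr2NEt, CH2Cl2, −78 → 0 °C; 11, −78 → 0 °C; pH 7 buffer, MeOH, H2O2, 0 °C
Reagents that add atoms: none
Why: Auxiliary-controlled boron aldol (Evans syn-aldol), in which the Z-boron enolate adds through a closed chair (Zimmerman–Traxler) transition state on the enolate face opposite the benzyl group of the (R)-oxazolidinone, setting the α-aryl centre R (C4 of the target) and the carbinol centre R in a 2,3-syn relationship.

Step 9
Reactants: 13 syn-aldol imide
Product: 14 (2R,3R)-3-{2,4-bis(benzyloxy)-6-[2-(triethylsilyloxy)ethyl]phenyl}-2-[3,5-bis(benzyloxy)-2-bromophenyl]-3-hydroxy-N-methoxy-N-methylpropanamide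
Conditions: MeONHMe·HCl, AlMe3, CH2Cl2, −20 → 0 °C
Reagents that add atoms: N,O-dimethylhydroxylamine hydrochloride, CNOC.Cl
Why: Transamination of the imide with the aluminium amide reagent (Weinreb amide formation), directed to the exocyclic carbonyl by the aluminium alkoxide of the free β-hydroxyl, releases the auxiliary without touching either new stereocentre.

Step 10
Reactants: 14 hydroxy Weinreb amide
Product: 15 (3R,4R)-4-{2,4-bis(benzyloxy)-6-[2-(triethylsilyloxy)ethyl]phenyl}-3-[3,5-bis(benzyloxy)-2-bromophenyl]-4-hydroxybutan-2-one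
Conditions: MeMgBr (excess), THF, −20 → 0 °C; then cold H2O
Reagents that add atoms: methylmagnesium bromide, C[Mg]Br
Why: Weinreb ketone synthesis, in which MeMgBr adds once after deprotonating the hydroxyl and the chelated tetrahedral intermediate keeps the carbonyl masked until the cold quench, so that retro-aldol cleavage and epimerisation of the α-aryl centre are avoided.

Step 11
Reactants: 15 β-hydroxy methyl ketone
Product: 16 (1R,2R)-1-{2,4-bis(benzyloxy)-6-[2-(triethylsilyloxy)ethyl]phenyl}-2-[3,5-bis(benzyloxy)-2-bromophenyl]-3-oxobutyl 2-bromoacetate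
Conditions: BrCH2COBr, pyridine, CH2Cl2, −40 → 0 °C
Reagents that add atoms: bromoacetyl bromide, BrCC(Br)=O
Why: O-acylation of the secondary benzylic alcohol with the reactive acyl bromide and pyridine in the cold, conditions too weakly basic to enolise the α-aryl ketone or eliminate the new ester.

Step 12
Reactants: 16 β-bromoacetoxy ketone
Product: 18 (4R,5R,6R)-6-{2,4-bis(benzyloxy)-6-[2-(triethylsilyloxy)ethyl]phenyl}-5-[3,5-bis(benzyloxy)-2-bromophenyl]-4-hydroxy-4-methyloxan-2-one, via samarium ester enolate 17 (not isolated)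
Conditions: SmI2 (2.2 equiv), THF, −78 °C; then H2O
Reagents that add atoms: none
Why: SmI2-promoted intramolecular Reformatsky reaction, in which the trivalent samarium enolate adds to the ketone through a chair-like bicyclic transition state with samarium bridging the enolate and ketone oxygens, the 6-aryl group equatorial and the 5-aryl group axial on the far face, so that the hydroxyl is delivered axial and the new tertiary centre (C3 of the target) forms R with its methyl cis to both aryl groups (1,3-induction from the carbinol carbon).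

Step 13
Reactants: 18 hydroxy lactone
Product: 19 (4R,5R,6R)-6-{2,4-bis(benzyloxy)-6-[2-(triethylsilyloxy)ethyl]phenyl}-5-[3,5-bis(benzyloxy)-2-bromophenyl]-4-methyl-4-(triethylsilyloxy)oxan-2-one
Conditions: TESOTf, 2,6-lutidine, CH2Cl2, −78 → 0 °C
Reagents that add atoms: triethylsilyl trifluoromethanesulfonate, CC[Si](CC)(CC)OS(=O)(=O)C(F)(F)F
Why: Silylation of the tertiary alcohol with the silyl triflate blocks the alkoxide that would otherwise trigger retro-aldol cleavage after the ring switch.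

Step 14
Reactants: 19 silylated bromo lactone
Product: 22 (3R,4R)-6,8-bis(benzyloxy)-4-[(R)-{2,4-bis(benzyloxy)-6-[2-(triethylsilyloxy)ethyl]phenyl}(hydroxy)methyl]-3-methyl-3-(triethylsilyloxy)-3,4-dihydronaphthalen-1(2H)-one, via aryllithium 20 (not isolated), via bridged lithium hemiketalate 21 (not isolated)
Conditions: t-BuLi (2.1 equiv), THF, −100 → −78 °C; then H2O
Reagents that add atoms: none
Why: t-BuLi exchanges the aryl bromide at −100 °C faster than it adds to or enolises the lactone, and the second equivalent destroys the tert-butyl bromide formed; the aryllithium 20, whose aryl ring sits axial on C5 of the all-cis lactone chair (4-methyl and 6-aryl equatorial), reaches over the ring and attacks the lactone carbonyl through a boat-like transition state to give the bridged hemiketalate 21. This intermediate opens by expelling the benzylic alkoxide, at the latest on quench, because the conjugated aryl ketone is favoured over the strained bicyclic lactol, so the lactone ring is exchanged for ring B. The closest known reaction type is the Parham cyclisation, the anionic cycloacylation of an aryllithium onto an ester or lactone. One ring (ring B) closes, 6-exo-trig, through the new C1–C8a bond. No new stereocentre is formed: C3 and C4 are carried unchanged from C4 and C5 of the lactone, and the carbinol centre from C6. The step needs chemoselectivity only: exchange before carbonyl attack is secured by the rate of bromine–lithium exchange in the cold and by the ortho benzyloxy group that stabilises the aryllithium, and a single acylation is secured by the hemiketalate, which masks the ketone until work-up, and by the silyl ether, which prevents retro-aldol cleavage.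

Step 15
Reactants: 22 tetralone carbinol
Product: 23 (3R,4S)-6,8-bis(benzyloxy)-4-{2,4-bis(benzyloxy)-6-[2-(triethylsilyloxy)ethyl]benzoyl}-3-methyl-3-(triethylsilyloxy)-3,4-dihydronaphthalen-1(2H)-one
Conditions: Dess–Martin periodinane, CH2Cl2, 0 °C → rt
Reagents that add atoms: none
Why: Dess–Martin oxidation of the secondary benzylic carbinol to the aroyl ketone under neutral conditions, done before the side arm is unmasked so that no lactol can form between the carbinol and the later aldehyde, and with no base that could epimerise C4.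

Step 16
Reactants: 23 aroyl ketone with silylated arm
Product: 24 (3R,4S)-6,8-bis(benzyloxy)-4-[2,4-bis(benzyloxy)-6-(2-hydroxyethyl)benzoyl]-3-methyl-3-(triethylsilyloxy)-3,4-dihydronaphthalen-1(2H)-one
Conditions: PPTS (cat.), MeOH/CH2Cl2, 0 °C
Reagents that add atoms: none
Why: Acid-catalysed methanolysis removes the unhindered primary triethylsilyl ether much faster than the hindered tertiary one (steric differentiation of silyl ethers).

Step 17
Reactants: 24 primary alcohol
Product: 25 (3R,4S)-6,8-bis(benzyloxy)-4-[2,4-bis(benzyloxy)-6-(2-oxoethyl)benzoyl]-3-methyl-3-(triethylsilyloxy)-3,4-dihydronaphthalen-1(2H)-one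
Conditions: Dess–Martin periodinane, CH2Cl2, 0 °C → rt
Reagents that add atoms: none
Why: Dess–Martin oxidation of the primary alcohol to the arylacetaldehyde under neutral conditions, which avoids enolisation of the aldehyde and of the C4–H.

Step 18
Reactants: 26 2,2,6-trimethyl-4H-1,3-dioxin-4-one
Product: 27 [(2,2-dimethyl-6-methylidene-6H-1,3-dioxin-4-yl)oxy]trimethylsilane
Conditions: lithium diisopropylamide, THF, −78 °C; TMSCl
Reagents that add atoms: chlorotrimethylsilane, C[Si](C)(C)Cl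
Why: γ-Deprotonation of the dioxinone and O-silylation of the dienolate give the silyl dienol ether, the standard vinylogous nucleophile of this acetoacetate equivalent.

Step 19
Reactants: 25 arylacetaldehyde; 27 silyl dienol ether
Product: 28 (3R,4S)-6,8-bis(benzyloxy)-4-{2,4-bis(benzyloxy)-6-[3-(2,2-dimethyl-4-oxo-4H-1,3-dioxin-6-yl)-2-hydroxypropyl]benzoyl}-3-methyl-3-(triethylsilyloxy)-3,4-dihydronaphthalen-1(2H)-one
Conditions: 27, BF3·OEt2, CH2Cl2, −78 °C; aqueous work-up
Reagents that add atoms: none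
Why: Vinylogous Mukaiyama aldol addition, in which BF3·OEt2 activates the aldehyde, far more electrophilic than the two hindered aryl ketones, and the dienol ether attacks through its terminal methylene; the new carbinol centre is not controlled and need not be.

Step 20
Reactants: 28 hydroxy dioxinone
Product: 29 (3R,4S)-6,8-bis(benzyloxy)-4-{2,4-bis(benzyloxy)-6-[3-(2,2-dimethyl-4-oxo-4H-1,3-dioxin-6-yl)-2-oxopropyl]benzoyl}-3-methyl-3-(triethylsilyloxy)-3,4-dihydronaphthalen-1(2H)-one
Conditions: Dess–Martin periodinane, CH2Cl2, 0 °C → rt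
Reagents that add atoms: none
Why: Dess–Martin oxidation of the secondary alcohol gives the β-keto dioxinone, a conversion this reagent performs without attacking the active methylene.

Step 21
Reactants: 29 keto dioxinone
Product: 31 (3R,4S)-6,8-bis(benzyloxy)-4-{2,4-bis(benzyloxy)-6-[(4-hydroxy-2-oxo-2H-pyran-6-yl)methyl]benzoyl}-3-methyl-3-(triethylsilyloxy)-3,4-dihydronaphthalen-1(2H)-one, via acylketene 30 (not isolated)
Conditions: toluene, 110 °C
Reagents that add atoms: none
Why: Thermal retro-[4+2] loss of acetone from the dioxinone gives an acylketene that is captured by the enol oxygen of the side-chain ketone (6π-electrocyclisation of the enol form), closing the 4-hydroxy-2-pyranone without acid or base.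

Step 22
Reactants: 31 silylated pyranone
Product: 32 (3R,4S)-6,8-bis(benzyloxy)-4-{2,4-bis(benzyloxy)-6-[(4-hydroxy-2-oxo-2H-pyran-6-yl)methyl]benzoyl}-3-hydroxy-3-methyl-3,4-dihydronaphthalen-1(2H)-one
Conditions: HF·pyridine, pyridine, THF, 0 °C → rt
Reagents that add atoms: none
Why: Fluoride-mediated cleavage of the tertiary triethylsilyl ether with buffered HF·pyridine, mildly acidic conditions under which the β-hydroxy ketone should neither cleave by retro-aldol reaction nor eliminate.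

Step 23
Reactants: 32 tetrabenzyl ether
Product: 33 (3R,4S)-4-{2,4-dihydroxy-6-[(4-hydroxy-2-oxo-2H-pyran-6-yl)methyl]benzoyl}-3,6,8-trihydroxy-3-methyl-3,4-dihydronaphthalen-1(2H)-one
Conditions: H2 (1 atm), 10% Pd/C, EtOAc/MeOH, rt
Reagents that add atoms: none
Why: Catalytic hydrogenolysis of the four aryl benzyl ethers at atmospheric pressure, under which the hindered aryl ketones and the pyranone are expected to persist, gives the target with C3 and C4 untouched.

**Compound list**

1 | methyl 2-(3,5-dihydroxyphenyl)acetate | COC(=O)Cc1cc(O)cc(O)c1 | starting material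
2 | methyl 2-[3,5-bis(benzyloxy)phenyl]acetate | COC(=O)Cc1cc(OCc2ccccc2)cc(OCc2ccccc2)c1 | intermediate
3 | methyl 2-[3,5-bis(benzyloxy)-2-bromophenyl]acetate | COC(=O)Cc1cc(OCc2ccccc2)cc(OCc2ccccc2)c1Br | intermediate
4 | 2-[3,5-bis(benzyloxy)-2-bromophenyl]acetic acid | OC(=O)Cc1cc(OCc2ccccc2)cc(OCc2ccccc2)c1Br | intermediate
5 | (R)-4-benzyl-1,3-oxazolidin-2-one | O=C1N[C@H](Cc2ccccc2)CO1 | starting material
6 | mixed anhydride of 4 with pivalic acid | CC(C)(C)C(=O)OC(=O)Cc1cc(OCc2ccccc2)cc(OCc2ccccc2)c1Br | intermediate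
7 | (R)-4-benzyl-3-{2-[3,5-bis(benzyloxy)-2-bromophenyl]acetyl}-1,3-oxazolidin-2-one | O=C(Cc1cc(OCc2ccccc2)cc(OCc2ccccc2)c1Br)N1[C@H](Cc2ccccc2)COC1=O | intermediate
8 | 2-[3,5-bis(benzyloxy)-2-bromophenyl]ethan-1-ol | OCCc1cc(OCc2ccccc2)cc(OCc2ccccc2)c1Br | intermediate
9 | {2-[3,5-bis(benzyloxy)-2-bromophenyl]ethoxy}triethylsilane | CC[Si](CC)(CC)OCCc1cc(OCc2ccccc2)cc(OCc2ccccc2)c1Br | intermediate
10 | {2,4-bis(benzyloxy)-6-[2-(triethylsilyloxy)ethyl]phenyl}lithium | CC[Si](CC)(CC)OCCc1cc(OCc2ccccc2)cc(OCc2ccccc2)c1[Li] | intermediate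
11 | 2,4-bis(benzyloxy)-6-[2-(triethylsilyloxy)ethyl]benzaldehyde | O=Cc1c(OCc2ccccc2)cc(OCc2ccccc2)cc1CCO[Si](CC)(CC)CC | intermediate
12 | (Z)-dibutylboron enolate of imide 7 (boron-bound oxygen cis to the aryl group) | CCCCB(CCCC)O/C(=C\c1cc(OCc2ccccc2)cc(OCc2ccccc2)c1Br)N1[C@H](Cc2ccccc2)COC1=O | intermediate
13 | (R)-4-benzyl-3-[(2R,3R)-3-{2,4-bis(benzyloxy)-6-[2-(triethylsilyloxy)ethyl]phenyl}-2-[3,5-bis(benzyloxy)-2-bromophenyl]-3-hydroxypropanoyl]-1,3-oxazolidin-2-one (syn-aldol) | O=C(N1[C@H](Cc2ccccc2)COC1=O)[C@H](c1cc(OCc2ccccc2)cc(OCc2ccccc2)c1Br)[C@@H](O)c1c(OCc2ccccc2)cc(OCc2ccccc2)cc1CCO[Si](CC)(CC)CC | intermediate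
14 | (2R,3R)-3-{2,4-bis(benzyloxy)-6-[2-(triethylsilyloxy)ethyl]phenyl}-2-[3,5-bis(benzyloxy)-2-bromophenyl]-3-hydroxy-N-methoxy-N-methylpropanamide | CON(C)C(=O)[C@H](c1cc(OCc2ccccc2)cc(OCc2ccccc2)c1Br)[C@@H](O)c1c(OCc2ccccc2)cc(OCc2ccccc2)cc1CCO[Si](CC)(CC)CC | intermediate
15 | (3R,4R)-4-{2,4-bis(benzyloxy)-6-[2-(triethylsilyloxy)ethyl]phenyl}-3-[3,5-bis(benzyloxy)-2-bromophenyl]-4-hydroxybutan-2-one | CC(=O)[C@H](c1cc(OCc2ccccc2)cc(OCc2ccccc2)c1Br)[C@@H](O)c1c(OCc2ccccc2)cc(OCc2ccccc2)cc1CCO[Si](CC)(CC)CC | intermediate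
16 | (1R,2R)-1-{2,4-bis(benzyloxy)-6-[2-(triethylsilyloxy)ethyl]phenyl}-2-[3,5-bis(benzyloxy)-2-bromophenyl]-3-oxobutyl 2-bromoacetate | CC(=O)[C@H](c1cc(OCc2ccccc2)cc(OCc2ccccc2)c1Br)[C@@H](OC(=O)CBr)c1c(OCc2ccccc2)cc(OCc2ccccc2)cc1CCO[Si](CC)(CC)CC | intermediate
17 | diiodosamarium ester enolate of 16 (trivalent samarium on the enolate oxygen) | CC(=O)[C@H](c1cc(OCc2ccccc2)cc(OCc2ccccc2)c1Br)[C@@H](OC(=C)O[Sm](I)I)c1c(OCc2ccccc2)cc(OCc2ccccc2)cc1CCO[Si](CC)(CC)CC | intermediate
18 | (4R,5R,6R)-6-{2,4-bis(benzyloxy)-6-[2-(triethylsilyloxy)ethyl]phenyl}-5-[3,5-bis(benzyloxy)-2-bromophenyl]-4-hydroxy-4-methyloxan-2-one (4-methyl, 5-aryl and 6-aryl mutually cis, hydroxyl trans to both aryl groups) | O=C1C[C@@](C)(O)[C@H](c2cc(OCc3ccccc3)cc(OCc3ccccc3)c2Br)[C@H](c2c(OCc3ccccc3)cc(OCc3ccccc3)cc2CCO[Si](CC)(CC)CC)O1 | intermediate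
19 | (4R,5R,6R)-6-{2,4-bis(benzyloxy)-6-[2-(triethylsilyloxy)ethyl]phenyl}-5-[3,5-bis(benzyloxy)-2-bromophenyl]-4-methyl-4-(triethylsilyloxy)oxan-2-one | O=C1C[C@@](C)(O[Si](CC)(CC)CC)[C@H](c2cc(OCc3ccccc3)cc(OCc3ccccc3)c2Br)[C@H](c2c(OCc3ccccc3)cc(OCc3ccccc3)cc2CCO[Si](CC)(CC)CC)O1 | intermediate
20 | aryllithium from 19 (lithium in place of bromine) | O=C1C[C@@](C)(O[Si](CC)(CC)CC)[C@H](c2cc(OCc3ccccc3)cc(OCc3ccccc3)c2[Li])[C@H](c2c(OCc3ccccc3)cc(OCc3ccccc3)cc2CCO[Si](CC)(CC)CC)O1 | intermediate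
21 | bridged lithium hemiketalate (C1–C8a bond formed, lactone oxygen still on C1; benzo-fused 2-oxabicyclo[2.2.2]octane) | [Li]O[C@]12C[C@@](C)(O[Si](CC)(CC)CC)[C@H](c3cc(OCc4ccccc4)cc(OCc4ccccc4)c13)[C@H](c1c(OCc3ccccc3)cc(OCc3ccccc3)cc1CCO[Si](CC)(CC)CC)O2 | intermediate
22 | (3R,4R)-6,8-bis(benzyloxy)-4-[(R)-{2,4-bis(benzyloxy)-6-[2-(triethylsilyloxy)ethyl]phenyl}(hydroxy)methyl]-3-methyl-3-(triethylsilyloxy)-3,4-dihydronaphthalen-1(2H)-one | C[C@@]1(O[Si](CC)(CC)CC)CC(=O)c2c(OCc3ccccc3)cc(OCc3ccccc3)cc2[C@@H]1[C@@H](O)c1c(OCc2ccccc2)cc(OCc2ccccc2)cc1CCO[Si](CC)(CC)CC | intermediate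
23 | (3R,4S)-6,8-bis(benzyloxy)-4-{2,4-bis(benzyloxy)-6-[2-(triethylsilyloxy)ethyl]benzoyl}-3-methyl-3-(triethylsilyloxy)-3,4-dihydronaphthalen-1(2H)-one | C[C@@]1(O[Si](CC)(CC)CC)CC(=O)c2c(OCc3ccccc3)cc(OCc3ccccc3)cc2[C@@H]1C(=O)c1c(OCc2ccccc2)cc(OCc2ccccc2)cc1CCO[Si](CC)(CC)CC | intermediate
24 | (3R,4S)-6,8-bis(benzyloxy)-4-[2,4-bis(benzyloxy)-6-(2-hydroxyethyl)benzoyl]-3-methyl-3-(triethylsilyloxy)-3,4-dihydronaphthalen-1(2H)-one | C[C@@]1(O[Si](CC)(CC)CC)CC(=O)c2c(OCc3ccccc3)cc(OCc3ccccc3)cc2[C@@H]1C(=O)c1c(OCc2ccccc2)cc(OCc2ccccc2)cc1CCO | intermediate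
25 | (3R,4S)-6,8-bis(benzyloxy)-4-[2,4-bis(benzyloxy)-6-(2-oxoethyl)benzoyl]-3-methyl-3-(triethylsilyloxy)-3,4-dihydronaphthalen-1(2H)-one | C[C@@]1(O[Si](CC)(CC)CC)CC(=O)c2c(OCc3ccccc3)cc(OCc3ccccc3)cc2[C@@H]1C(=O)c1c(OCc2ccccc2)cc(OCc2ccccc2)cc1CC=O | intermediate
26 | 2,2,6-trimethyl-4H-1,3-dioxin-4-one | CC1=CC(=O)OC(C)(C)O1 | starting material
27 | [(2,2-dimethyl-6-methylidene-6H-1,3-dioxin-4-yl)oxy]trimethylsilane | C=C1C=C(O[Si](C)(C)C)OC(C)(C)O1 | intermediate
28 | (3R,4S)-6,8-bis(benzyloxy)-4-{2,4-bis(benzyloxy)-6-[3-(2,2-dimethyl-4-oxo-4H-1,3-dioxin-6-yl)-2-hydroxypropyl]benzoyl}-3-methyl-3-(triethylsilyloxy)-3,4-dihydronaphthalen-1(2H)-one (both epimers at the side-chain carbinol) | C[C@@]1(O[Si](CC)(CC)CC)CC(=O)c2c(OCc3ccccc3)cc(OCc3ccccc3)cc2[C@@H]1C(=O)c1c(OCc2ccccc2)cc(OCc2ccccc2)cc1CC(O)CC1=CC(=O)OC(C)(C)O1 | intermediate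
29 | (3R,4S)-6,8-bis(benzyloxy)-4-{2,4-bis(benzyloxy)-6-[3-(2,2-dimethyl-4-oxo-4H-1,3-dioxin-6-yl)-2-oxopropyl]benzoyl}-3-methyl-3-(triethylsilyloxy)-3,4-dihydronaphthalen-1(2H)-one | C[C@@]1(O[Si](CC)(CC)CC)CC(=O)c2c(OCc3ccccc3)cc(OCc3ccccc3)cc2[C@@H]1C(=O)c1c(OCc2ccccc2)cc(OCc2ccccc2)cc1CC(=O)CC1=CC(=O)OC(C)(C)O1 | intermediate
30 | acylketene from 29 (side arm CH2–CO–CH2–CO–CH=C=O) | C[C@@]1(O[Si](CC)(CC)CC)CC(=O)c2c(OCc3ccccc3)cc(OCc3ccccc3)cc2[C@@H]1C(=O)c1c(OCc2ccccc2)cc(OCc2ccccc2)cc1CC(=O)CC(=O)C=C=O | intermediate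
31 | (3R,4S)-6,8-bis(benzyloxy)-4-{2,4-bis(benzyloxy)-6-[(4-hydroxy-2-oxo-2H-pyran-6-yl)methyl]benzoyl}-3-methyl-3-(triethylsilyloxy)-3,4-dihydronaphthalen-1(2H)-one | C[C@@]1(O[Si](CC)(CC)CC)CC(=O)c2c(OCc3ccccc3)cc(OCc3ccccc3)cc2[C@@H]1C(=O)c1c(OCc2ccccc2)cc(OCc2ccccc2)cc1Cc1cc(O)cc(=O)o1 | intermediate
32 | (3R,4S)-6,8-bis(benzyloxy)-4-{2,4-bis(benzyloxy)-6-[(4-hydroxy-2-oxo-2H-pyran-6-yl)methyl]benzoyl}-3-hydroxy-3-methyl-3,4-dihydronaphthalen-1(2H)-one | C[C@@]1(O)CC(=O)c2c(OCc3ccccc3)cc(OCc3ccccc3)cc2[C@@H]1C(=O)c1c(OCc2ccccc2)cc(OCc2ccccc2)cc1Cc1cc(O)cc(=O)o1 | intermediate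
33 | (3R,4S)-4-{2,4-dihydroxy-6-[(4-hydroxy-2-oxo-2H-pyran-6-yl)methyl]benzoyl}-3,6,8-trihydroxy-3-methyl-3,4-dihydronaphthalen-1(2H)-one (CNP0197349.1) | C[C@@]1(O)CC(=O)c2c(O)cc(O)cc2[C@@H]1C(=O)c1c(O)cc(O)cc1Cc1cc(O)cc(=O)o1 | target

**Step count and risks**

Total: 23 steps. Longest linear sequence: 20 steps (1, 2, 5–17, 19–23); steps 3–4 and step 18 are side branches.

Steps most likely to fail:

1. Step 14 (ring switch). The aryllithium may be quenched by proton transfer from the lactone α-methylene or from a benzylic ether position before it reaches the carbonyl, or the boat-like approach over the lactone ring may be too slow in the cold. Fallback: setting out from 19, the lactone is opened with the aluminium amide from AlMe3 and MeONHMe·HCl to the open-chain hydroxy Weinreb amide F1. Treatment with t-BuLi (3.1 equiv, the first equivalent forming the alkoxide) in THF at −100 °C then lets the aryllithium acylate itself on the Weinreb amide through a freely rotating chain and a chelated tetrahedral intermediate, and aqueous work-up comes back to the route at 22.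

2. Step 12 (samarium Reformatsky lactonisation). Facial control at the new tertiary centre may erode if the axial α-aryl group distorts the bridged chair, and the bromoacetate may be lost by β-elimination or the α-aryl centre epimerised before reduction. Fallback: setting out from 14, allylmagnesium bromide (THF, −78 °C) gives the allyl ketone F2. MeMgBr then adds to its magnesium alkoxide chelate from the face away from the α-aryl group, which should give the diol F3 with the same configuration at the tertiary carbinol. Cleavage of the alkene with OsO4 (cat.) and NaIO4 gives an aldehyde that closes to the lactol F4, and oxidation with TEMPO (cat.) and PhI(OAc)2 comes back to the route at 18.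

3. Step 8 (boron aldol). Addition of the boron enolate to the doubly ortho-substituted, electron-rich aldehyde may be slow, and the aldolate may revert on work-up. Fallback: setting out from 4, coupling with (S)-4-benzyl-1,3-thiazolidine-2-thione (DCC, DMAP cat.) gives the N-acyl thiazolidinethione F5. Its chlorotitanium enolate (TiCl4, iPr2NEt 1 equiv, CH2Cl2, −78 °C) adds to 11, which is activated on titanium, through the chelated transition state and should give the (2R,3R)-syn adduct F6. MeONHMe·HCl with imidazole displaces the auxiliary directly and comes back to the route at 14.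

**Further compounds**

F1 | step 14 | (3R,4R,5R)-5-{2,4-bis(benzyloxy)-6-[2-(triethylsilyloxy)ethyl]phenyl}-4-[3,5-bis(benzyloxy)-2-bromophenyl]-5-hydroxy-N-methoxy-N,3-dimethyl-3-(triethylsilyloxy)pentanamide | CON(C)C(=O)C[C@@](C)(O[Si](CC)(CC)CC)[C@H](c1cc(OCc2ccccc2)cc(OCc2ccccc2)c1Br)[C@H](c1c(OCc2ccccc2)cc(OCc2ccccc2)cc1CCO[Si](CC)(CC)CC)O
F2 | step 12 | (1R,2R)-1-{2,4-bis(benzyloxy)-6-[2-(triethylsilyloxy)ethyl]phenyl}-2-[3,5-bis(benzyloxy)-2-bromophenyl]-1-hydroxyhex-5-en-3-one | C=CCC(=O)[C@H](c1cc(OCc2ccccc2)cc(OCc2ccccc2)c1Br)[C@@H](O)c1c(OCc2ccccc2)cc(OCc2ccccc2)cc1CCO[Si](CC)(CC)CC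
F3 | step 12 | (1R,2R,3R)-1-{2,4-bis(benzyloxy)-6-[2-(triethylsilyloxy)ethyl]phenyl}-2-[3,5-bis(benzyloxy)-2-bromophenyl]-3-methylhex-5-ene-1,3-diol | C=CC[C@@](C)(O)[C@H](c1cc(OCc2ccccc2)cc(OCc2ccccc2)c1Br)[C@@H](O)c1c(OCc2ccccc2)cc(OCc2ccccc2)cc1CCO[Si](CC)(CC)CC
F4 | step 12 | (4R,5R,6R)-6-{2,4-bis(benzyloxy)-6-[2-(triethylsilyloxy)ethyl]phenyl}-5-[3,5-bis(benzyloxy)-2-bromophenyl]-4-methyloxane-2,4-diol (lactol, both anomers) | OC1C[C@@](C)(O)[C@H](c2cc(OCc3ccccc3)cc(OCc3ccccc3)c2Br)[C@H](c2c(OCc3ccccc3)cc(OCc3ccccc3)cc2CCO[Si](CC)(CC)CC)O1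
F5 | step 8 | 2-[3,5-bis(benzyloxy)-2-bromophenyl]-1-[(S)-4-benzyl-2-thioxo-1,3-thiazolidin-3-yl]ethan-1-one | O=C(Cc1cc(OCc2ccccc2)cc(OCc2ccccc2)c1Br)N1[C@@H](Cc2ccccc2)CSC1=S
F6 | step 8 | (2R,3R)-3-{2,4-bis(benzyloxy)-6-[2-(triethylsilyloxy)ethyl]phenyl}-2-[3,5-bis(benzyloxy)-2-bromophenyl]-1-[(S)-4-benzyl-2-thioxo-1,3-thiazolidin-3-yl]-3-hydroxypropan-1-one | O=C(N1[C@@H](Cc2ccccc2)CSC1=S)[C@H](c1cc(OCc2ccccc2)cc(OCc2ccccc2)c1Br)[C@@H](O)c1c(OCc2ccccc2)cc(OCc2ccccc2)cc1CCO[Si](CC)(CC)CC
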